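**Plan**

- Retrosynthesis cuts, in this order: the three O–CH2OMe bonds; the C3=C4 double bond of the pyran ring; the vinyl C=C on C4a; the O1–C2 ether bond; the C4a–CHO bond; the C8–CH2 bond of the prenyl group; the bond from the arene (C6) to the ketone carbon.
- Enabling feature: C3=C4 is the one bond of the 2,2-dimethyl-2H-pyran ring that is neither a bond to the hexasubstituted benzene ring (at C4a, C8a) nor a bond to quaternary C2. Both of its carbons are CH, so it can be made last from a vinyl group on C4a and the vinyl group of a 2-methylbut-3-en-2-yl ether on O1.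
- Forward: phloroglucinol is converted to its bis-MOM ether and then to the 1,1-dimethylallyl ether. Lithiation between the MOM ethers, addition to 4-(methoxymethoxy)benzaldehyde and oxidation give the benzophenone.
- A Claisen shift then moves the allyl unit from oxygen to carbon as the prenyl group. ortho-Formylation, a second O-allylation and methylenation give the diene.
- Both benzene rings are bought; the pyran is the only ring made, closed by metathesis in the penultimate step, after which acid frees the three phenols.
- Stereochemistry: the target has no stereocentre. C3=C4 is cis because it lies in a six-membered ring, and the prenyl olefin carries two identical methyl groups.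

Key step: step 11

Remark on the chemistry: benzophenone locants used below are C1 (carbonyl-bearing carbon), C2 and C6 (MOM ethers), C3 (prenyl = 3-methylbut-2-enyl), C4 (ether oxygen, later O1) and C5 (later C4a). Carbinol 10 and dienone 12 are racemic and lose their centres in the next operation.

**Route**

Step 1
Reactants: 1 phloroglucinol
Product: 3 3,5-bis(methoxymethoxy)phenol, via mono-MOM ether 2 (not isolated)
Conditions: NaH (2.0 equiv), MOMCl (2.0 equiv), DMF, 0 °C to rt
Reagents that add atoms: chloromethyl methyl ether, COCCl
Why: Williamson-type O-alkylation of the sodium phenoxides with the chloromethyl ether should give the bis-ether as the main component of a statistical mixture, from which it is separated by chromatography while the mono-ether is resubmitted.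

Step 2
Reactants: 4 2-methylbut-3-en-2-ol
Product: 5 tert-butyl 2-methylbut-3-en-2-yl carbonate
Conditions: n-BuLi, THF, −78 to 0 °C; then Boc2O, 0 °C to rt
Reagents that add atoms: di-tert-butyl dicarbonate, CC(C)(C)OC(=O)OC(=O)OC(C)(C)C
Why: O-acylation of the lithium alkoxide of a tertiary allylic alcohol with Boc2O is the standard way to the mixed tert-butyl carbonate, and loss of carbon dioxide from the leaving group makes it irreversible.

Step 3
Reactants: 3 3,5-bis(methoxymethoxy)phenol; 5 tert-butyl 2-methylbut-3-en-2-yl carbonate
Product: 6 1,3-bis(methoxymethoxy)-5-[(2-methylbut-3-en-2-yl)oxy]benzene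
Conditions: Pd(PPh3)4 (5 mol %), THF, 0–5 °C
Reagents that add atoms: none
Why: In this Tsuji–Trost O-allylation zerovalent palladium ionises the tertiary carbonate, the tert-butoxide set free deprotonates the phenol, and the phenoxide attacks the more substituted terminus of the 1,1-dimethylallyl complex under kinetic control in the cold, which should give the tertiary aryl ether.

Step 4
Reactants: 7 4-hydroxybenzaldehyde
Product: 8 4-(methoxymethoxy)benzaldehyde
Conditions: MOMCl, K2CO3, acetone, rt
Reagents that add atoms: chloromethyl methyl ether, COCCl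
Why: O-alkylation of the acidic para-formyl phenoxide with the chloromethyl ether (MOM protection) is routine.

Step 5
Reactants: 6 1,3-bis(methoxymethoxy)-5-[(2-methylbut-3-en-2-yl)oxy]benzene; 8 4-(methoxymethoxy)benzaldehyde
Product: 10 {2,6-bis(methoxymethoxy)-4-[(2-methylbut-3-en-2-yl)oxy]phenyl}[4-(methoxymethoxy)phenyl]methanol (racemic), via aryllithium 9 (not isolated)
Conditions: s-BuLi, TMEDA, THF, −78 °C, 1 h; then 8, −78 to 0 °C; aq. NH4Cl
Reagents that add atoms: none
Why: Directed ortho metalation removes the hydrogen between the two MOM ethers, the most acidic and doubly chelated position, while the tertiary allyl ether has no hydrogen on its oxygen-bearing carbon and should be left alone at −78 °C; 1,2-addition of the aryllithium to the aldehyde then gives a carbinol whose racemic centre is removed in step 6.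

Step 6
Reactants: 10 the diaryl carbinol
Product: 11 2,6,4'-tris(methoxymethoxy)-4-[(2-methylbut-3-en-2-yl)oxy]benzophenone
Conditions: Dess–Martin periodinane, pyridine, CH2Cl2, 0 °C to rt
Reagents that add atoms: none
Why: Dess–Martin oxidation of a secondary diaryl carbinol to the ketone is reliable, and the pyridine buffer shields the MOM ethers, the tertiary allyl ether and the ionisable electron-rich benzhydrol from acetic acid.

Step 7
Reactants: 11 2,6,4'-tris(methoxymethoxy)-4-[(2-methylbut-3-en-2-yl)oxy]benzophenone
Product: 13 4-hydroxy-2,6,4'-tris(methoxymethoxy)-3-prenylbenzophenone, via ortho-dienone 12 (not isolated)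
Conditions: PhMe, 110 °C
Reagents that add atoms: none
Why: The aromatic Claisen rearrangement ([3,3] shift) of the aryl 1,1-dimethylallyl ether delivers the allyl terminus to one of the two equivalent free ortho carbons (the para carbon is blocked by the aroyl group), and tautomerisation of the dienone should give the ortho-prenyl phenol with the free hydroxyl needed next.

Step 8
Reactants: 13 4-hydroxy-2,6,4'-tris(methoxymethoxy)-3-prenylbenzophenone
Product: 15 5-formyl-4-hydroxy-2,6,4'-tris(methoxymethoxy)-3-prenylbenzophenone, via salicyl alcohol 14 (not isolated)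
Conditions: MgCl2, Et3N, (CH2O)n, MeCN, 80 °C
Reagents that add atoms: formaldehyde (as paraformaldehyde), C=O
Why: In the magnesium-mediated ortho-formylation of phenols (Casiraghi–Skattebøl reaction) the magnesium phenoxide delivers formaldehyde to the only free ortho carbon and a second formaldehyde accepts hydride from the resulting benzylic alkoxide, a process specific for the carbon next to the single free phenol that should leave the prenyl olefin, the MOM ethers and the ketone alone.

Step 9
Reactants: 15 5-formyl-4-hydroxy-2,6,4'-tris(methoxymethoxy)-3-prenylbenzophenone; 5 tert-butyl 2-methylbut-3-en-2-yl carbonate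
Product: 16 5-formyl-2,6,4'-tris(methoxymethoxy)-4-[(2-methylbut-3-en-2-yl)oxy]-3-prenylbenzophenone
Conditions: Pd(PPh3)4 (10 mol %), THF, 0–5 °C
Reagents that add atoms: none
Why: The same Tsuji–Trost O-allylation as in step 3, now on a more acidic salicylaldehyde-type phenol, should give the tertiary ether kinetically if it is kept cold and stopped at full conversion, before re-ionisation can lead to the linear prenyl ether.

Step 10
Reactants: 16 5-formyl-2,6,4'-tris(methoxymethoxy)-4-[(2-methylbut-3-en-2-yl)oxy]-3-prenylbenzophenone
Product: 17 2,6,4'-tris(methoxymethoxy)-4-[(2-methylbut-3-en-2-yl)oxy]-3-prenyl-5-vinylbenzophenone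
Conditions: Ph3PCH3Br, KOtBu, THF, 0 °C; then 16, 0 °C to rt
Reagents that add atoms: methyltriphenylphosphonium bromide, C[P+](c1ccccc1)(c1ccccc1)c1ccccc1.[Br-]
Why: Wittig methylenation is selective for the aldehyde because the diaryl ketone, flanked by two ortho MOM ethers on a hexasubstituted ring, is too hindered to add the ylide at this temperature.

Step 11
Reactants: 17 2,6,4'-tris(methoxymethoxy)-4-[(2-methylbut-3-en-2-yl)oxy]-3-prenyl-5-vinylbenzophenone
Product: 18 vismiaphenone E tris(methoxymethyl) ether, [5,7-bis(methoxymethoxy)-2,2-dimethyl-8-(3-methylbut-2-enyl)-2H-chromen-6-yl][4-(methoxymethoxy)phenyl]methanone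
Conditions: second-generation Grubbs catalyst RuCl2(=CHPh)(PCy3)(H2IMes) (5 mol %), CH2Cl2 (0.005 M), 40 °C
Reagents that add atoms: none
Why: The ruthenium benzylidene exchanges with one of the two terminal vinyl groups of 17, the new alkylidene adds across the other terminal olefin to a ruthenacyclobutane, and cycloreversion releases the cyclic olefin and a ruthenium methylidene, the sequence being driven by loss of ethylene. The closest known reaction type is the ring-closing metathesis of 2-vinylaryl allyl and 1,1-dimethylallyl ethers to 2H-chromenes. The pyran ring closes as a six-membered ring by joining the two terminal sp2 carbons of an octa-1,7-diene unit (C3=C4), the olefin being cis by ring constraint and no stereocentre being formed. The step needs chemoselectivity among three olefins: the two monosubstituted olefins engage the catalyst far faster than the trisubstituted prenyl group, and the six-membered closure should outrun the seven-membered closure between the ether olefin and the prenyl group that would expel isobutene. The gem-dimethyl group on the ether carbon favours the reactive conformer (Thorpe–Ingold effect), and because both ortho carbons and the para carbon of the aryl ether are substituted a Claisen shift has no productive outlet at 40 °C. High dilution suppresses cross metathesis, and the hindered ketone and the MOM ethers do not bind the catalyst.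

Step 12
Reactants: 18 vismiaphenone E tris(methoxymethyl) ether
Product: 19 vismiaphenone E
Conditions: HCl (ca. 1 M in MeOH), rt to 40 °C
Reagents that add atoms: none
Why: Acid-catalysed acetal exchange (MOM cleavage) transfers the three methoxymethyl groups to methanol as dimethoxymethane, the two ethers ortho to the carbonyl going fastest through hydrogen-bond assistance, and dilute acid at mild temperature should spare the prenyl group and the chromene olefin.

**Compound list**

1 | phloroglucinol (benzene-1,3,5-triol) | Oc1cc(O)cc(O)c1 | starting material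
2 | 5-(methoxymethoxy)benzene-1,3-diol | COCOc1cc(O)cc(O)c1 | intermediate
3 | 3,5-bis(methoxymethoxy)phenol | COCOc1cc(O)cc(OCOC)c1 | intermediate
4 | 2-methylbut-3-en-2-ol | C=CC(C)(C)O | starting material
5 | tert-butyl 2-methylbut-3-en-2-yl carbonate | C=CC(C)(C)OC(=O)OC(C)(C)C | intermediate
6 | 1,3-bis(methoxymethoxy)-5-[(2-methylbut-3-en-2-yl)oxy]benzene | C=CC(C)(C)Oc1cc(OCOC)cc(OCOC)c1 | intermediate
7 | 4-hydroxybenzaldehyde | O=Cc1ccc(O)cc1 | starting material
8 | 4-(methoxymethoxy)benzaldehyde | COCOc1ccc(C=O)cc1 | intermediate
9 | {2,6-bis(methoxymethoxy)-4-[(2-methylbut-3-en-2-yl)oxy]phenyl}lithium | [Li]c1c(OCOC)cc(OC(C)(C)C=C)cc1OCOC | intermediate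
10 | {2,6-bis(methoxymethoxy)-4-[(2-methylbut-3-en-2-yl)oxy]phenyl}[4-(methoxymethoxy)phenyl]methanol (racemic) | C=CC(C)(C)Oc1cc(OCOC)c(C(O)c2ccc(OCOC)cc2)c(OCOC)c1 | intermediate
11 | 2,6,4'-tris(methoxymethoxy)-4-[(2-methylbut-3-en-2-yl)oxy]benzophenone | C=CC(C)(C)Oc1cc(OCOC)c(C(=O)c2ccc(OCOC)cc2)c(OCOC)c1 | intermediate
12 | 4-[4-(methoxymethoxy)benzoyl]-3,5-bis(methoxymethoxy)-6-(3-methylbut-2-enyl)cyclohexa-2,4-dien-1-one (racemic) | CC(C)=CCC1C(=O)C=C(OCOC)C(C(=O)c2ccc(OCOC)cc2)=C1OCOC | intermediate
13 | 4-hydroxy-2,6,4'-tris(methoxymethoxy)-3-(3-methylbut-2-enyl)benzophenone | CC(C)=CCc1c(O)cc(OCOC)c(C(=O)c2ccc(OCOC)cc2)c1OCOC | intermediate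
14 | 4-hydroxy-5-(hydroxymethyl)-2,6,4'-tris(methoxymethoxy)-3-(3-methylbut-2-enyl)benzophenone | CC(C)=CCc1c(O)c(CO)c(OCOC)c(C(=O)c2ccc(OCOC)cc2)c1OCOC | intermediate
15 | 5-formyl-4-hydroxy-2,6,4'-tris(methoxymethoxy)-3-(3-methylbut-2-enyl)benzophenone | CC(C)=CCc1c(O)c(C=O)c(OCOC)c(C(=O)c2ccc(OCOC)cc2)c1OCOC | intermediate
16 | 5-formyl-2,6,4'-tris(methoxymethoxy)-4-[(2-methylbut-3-en-2-yl)oxy]-3-(3-methylbut-2-enyl)benzophenone | C=CC(C)(C)Oc1c(C=O)c(OCOC)c(C(=O)c2ccc(OCOC)cc2)c(OCOC)c1CC=C(C)C | intermediate
17 | 2,6,4'-tris(methoxymethoxy)-4-[(2-methylbut-3-en-2-yl)oxy]-3-(3-methylbut-2-enyl)-5-vinylbenzophenone | C=CC(C)(C)Oc1c(C=C)c(OCOC)c(C(=O)c2ccc(OCOC)cc2)c(OCOC)c1CC=C(C)C | intermediate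
18 | [5,7-bis(methoxymethoxy)-2,2-dimethyl-8-(3-methylbut-2-enyl)-2H-chromen-6-yl][4-(methoxymethoxy)phenyl]methanone | CC(C)=CCc1c(OCOC)c(C(=O)c2ccc(OCOC)cc2)c(OCOC)c2c1OC(C)(C)C=C2 | intermediate
19 | vismiaphenone E, [5,7-dihydroxy-2,2-dimethyl-8-(3-methylbut-2-enyl)-2H-chromen-6-yl](4-hydroxyphenyl)methanone | CC(C)=CCc1c(O)c(C(=O)c2ccc(O)cc2)c(O)c2c1OC(C)(C)C=C2 | target

**Step count**

Total: 12 steps. Longest linear sequence: 10 steps (1, 3, 5, 6, 7, 8, 9, 10, 11, 12, from phloroglucinol); steps 2 and 4 prepare the carbonate and the aldehyde.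

**Steps most likely to fail, with fallbacks**

Step 9. The hindered, hydrogen-bonded phenoxide may attack the allylpalladium complex too slowly, so that the complex eliminates to isoprene, or the tertiary ether may re-ionise and drift to the linear prenyl ether. The fallback sets out from 15 and forms the ether without a reversible ionisation. Copper-catalysed tert-propargylation with 3-chloro-3-methylbut-1-yne (CuCl2·2H2O cat., DBU, MeCN, 0 °C) should give 5-formyl-2,6,4'-tris(methoxymethoxy)-4-[(2-methylbut-3-yn-2-yl)oxy]-3-prenylbenzophenone F1. Semihydrogenation of the terminal alkyne (H2, Pd/CaCO3 poisoned with Pb(OAc)2, quinoline, EtOAc) would then return to the route at 16; the aldehyde and the trisubstituted prenyl olefin should not be reduced.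

Step 5. The alkyllithium may attack the tertiary allyl ether (displacement of the aryloxide with allylic transposition) or metalate next to the ether oxygen, which would be followed by cyclisation onto the olefin. The fallback sets out from 3 and keeps the allyl ether away from the organolithium:
- Silylation (TIPSCl, imidazole, DMF) gives [3,5-bis(methoxymethoxy)phenoxy]triisopropylsilane F2.
- Lithiation between the MOM ethers (n-BuLi, THF, 0 °C) gives [2,6-bis(methoxymethoxy)-4-(triisopropylsilyloxy)phenyl]lithium F3, which adds to aldehyde 8 to give [2,6-bis(methoxymethoxy)-4-(triisopropylsilyloxy)phenyl][4-(methoxymethoxy)phenyl]methanol F4.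
- Dess–Martin oxidation with pyridine gives 2,6,4'-tris(methoxymethoxy)-4-(triisopropylsilyloxy)benzophenone F5.
- Bu4NF in THF frees 4-hydroxy-2,6,4'-tris(methoxymethoxy)benzophenone F6.
- O-Allylation of F6 with carbonate 5 and Pd(PPh3)4, as in step 3, returns to the route at 11.

Step 8. The formylation may stall at the hydroxymethyl stage or proceed sluggishly, because the phenol carries a para-aroyl group and the free ortho carbon is flanked by a MOM ether; long heating with MgCl2 could also loosen the MOM ethers next to the ketone. The fallback sets out from 13 and separates carbon introduction from oxidation. Phenylboronic acid, paraformaldehyde and catalytic propionic acid in toluene at reflux (water removed) should give [5,7-bis(methoxymethoxy)-8-(3-methylbut-2-enyl)-2-phenyl-4H-1,3,2-benzodioxaborin-6-yl][4-(methoxymethoxy)phenyl]methanone F7 by boron-templated ortho-hydroxymethylation. Exchange with propane-1,3-diol releases salicyl alcohol 14, now isolated, and MnO2 in CH2Cl2 oxidises the benzylic alcohol, returning to the route at 15.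

**Further compounds**

F1 | step 9 | 5-formyl-2,6,4'-tris(methoxymethoxy)-4-[(2-methylbut-3-yn-2-yl)oxy]-3-(3-methylbut-2-enyl)benzophenone | C#CC(C)(C)Oc1c(C=O)c(OCOC)c(C(=O)c2ccc(OCOC)cc2)c(OCOC)c1CC=C(C)C
F2 | step 5 | [3,5-bis(methoxymethoxy)phenoxy]triisopropylsilane | COCOc1cc(O[Si](C(C)C)(C(C)C)C(C)C)cc(OCOC)c1
F3 | step 5 | [2,6-bis(methoxymethoxy)-4-(triisopropylsilyloxy)phenyl]lithium | [Li]c1c(OCOC)cc(O[Si](C(C)C)(C(C)C)C(C)C)cc1OCOC
F4 | step 5 | [2,6-bis(methoxymethoxy)-4-(triisopropylsilyloxy)phenyl][4-(methoxymethoxy)phenyl]methanol (racemic) | COCOc1ccc(C(O)c2c(OCOC)cc(O[Si](C(C)C)(C(C)C)C(C)C)cc2OCOC)cc1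
F5 | step 5 | 2,6,4'-tris(methoxymethoxy)-4-(triisopropylsilyloxy)benzophenone | COCOc1ccc(C(=O)c2c(OCOC)cc(O[Si](C(C)C)(C(C)C)C(C)C)cc2OCOC)cc1
F6 | step 5 | 4-hydroxy-2,6,4'-tris(methoxymethoxy)benzophenone | COCOc1ccc(C(=O)c2c(OCOC)cc(O)cc2OCOC)cc1
F7 | step 8 | [5,7-bis(methoxymethoxy)-8-(3-methylbut-2-enyl)-2-phenyl-4H-1,3,2-benzodioxaborin-6-yl][4-(methoxymethoxy)phenyl]methanone | CC(C)=CCc1c2OB(c3ccccc3)OCc2c(OCOC)c(C(=O)c3ccc(OCOC)cc3)c1OCOC
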